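**Retrosynthetic overview**
- The target is the 3,4-dimethylpent-3-enoate of 23, so the ester C–O bond is cut last: carbodiimide acylation of the side-chain carbinol, the two chelated peri phenols staying free.
- The strategy rests on ring A, the quinone ring C1–C4 fused to the benzenoid ring B. Its only C=C is C2=C3 (C2 bears the side chain, C3 a hydrogen) and it is flanked by the benzylic carbonyl carbons C1 and C4. Ring A is therefore opened at C2=C3 to a benzene with two adjacent allylic carbinols, closed by olefin metathesis and then oxidised.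
- The diene comes from the symmetrical 3,6-bis(methoxymethoxy)phthalaldehyde. The chiral 2-lithioalkene is added first and the adduct is trapped as a lactol; vinylmagnesium bromide in excess then opens the lactol and adds.
- The side-chain stereocentre is set by asymmetric transfer hydrogenation of a silyl ynone. The alkyne is converted to the 2-iodoalkene by internal-selective hydrostannation and iodination.
- Ring order: ring B is bought (2,5-dihydroxybenzaldehyde); ring A is the only ring formed, in step 12.

Key step: step 12

Remark on the chemistry: the 5,8-dihydroxy-1,4-naphthoquinone core exists as rapidly interconverting tautomers and is drawn with the side chain on the quinonoid ring, as in the target SMILES. The carbinol centres made in steps 10 and 11 are carried as epimer mixtures because the oxidation in step 13 removes them.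

**Route**

Step 1
Reactants: 1 2,5-dihydroxybenzaldehyde
Product: 2 2,5-bis(methoxymethoxy)benzaldehyde
Conditions: MOMCl (3 equiv), i-Pr2NEt (4 equiv), CH2Cl2, 0 °C → rt
Reagents that add atoms: chloromethyl methyl ether, COCCl
Why: O-alkylation of both phenols with an α-chloro ether (acetal formation) under amine base should proceed cleanly and leave the aldehyde untouched.

Step 2
Reactants: 2 2,5-bis(methoxymethoxy)benzaldehyde
Product: 5 3,6-bis(methoxymethoxy)benzene-1,2-dicarbaldehyde, via lithium amino alkoxide 3 (not isolated), via ortho-lithiated amino alkoxide 4 (not isolated)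
Conditions: LiN(Me)CH2CH2NMe2 (1.1 equiv, from the diamine and n-BuLi), THF, −20 °C; n-BuLi (3 equiv), −20 °C; DMF, −78 °C → rt; aq. NH4Cl
Reagents that add atoms: N,N-dimethylformamide, CN(C)C=O
Why: Comins directed ortho-metalation, in which the lithium amide adduct masks the aldehyde and, together with the C5 methoxymethyl ether, directs n-BuLi to the carbon between them, after which formylation with DMF and hydrolysis of both aminal alkoxides should give the symmetrical dialdehyde.

Step 3
Reactants: 6 4-methylpent-3-enoic acid
Product: 7 N-methoxy-N,4-dimethylpent-3-enamide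
Conditions: MeNH(OMe)·HCl, EDC·HCl, Et3N, CH2Cl2, 0 °C → rt
Reagents that add atoms: N,O-dimethylhydroxylamine hydrochloride, CNOC.Cl
Why: carbodiimide amide coupling to the Weinreb amide under mild conditions should leave the β,γ-alkene in place.

Step 4
Reactants: 7 N-methoxy-N,4-dimethylpent-3-enamide; 8 ethynyltrimethylsilane
Product: 10 6-methyl-1-(trimethylsilyl)hept-5-en-1-yn-3-one, via lithium (trimethylsilyl)acetylide 9 (not isolated)
Conditions: 8, n-BuLi, THF, −78 °C; then 7, −78 → 0 °C; cold aq. NH4Cl
Reagents that add atoms: none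
Why: Weinreb ketone synthesis, in which the acetylide adds once to give a chelated tetrahedral adduct that collapses to the ynone only on work-up, so over-addition and base-induced alkene migration should be avoided.

Step 5
Reactants: 10 6-methyl-1-(trimethylsilyl)hept-5-en-1-yn-3-one
Product: 11 (R)-6-methyl-1-(trimethylsilyl)hept-5-en-1-yn-3-ol
Conditions: Ru(p-cymene)[(R,R)-TsNCH(Ph)CH(Ph)NH] (1 mol %), i-PrOH, rt
Reagents that add atoms: none
Why: Noyori asymmetric transfer hydrogenation of an α,β-acetylenic ketone, in which the (R,R)-ligand is expected to deliver hydride to the face that gives the (R)-propargylic alcohol (the alkynyl group takes the site of the aryl group of aryl ketones), without reduction of alkyne or alkene.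

Step 6
Reactants: 11 (R)-6-methyl-1-(trimethylsilyl)hept-5-en-1-yn-3-ol
Product: 12 (R)-tert-butyldimethyl{[6-methyl-1-(trimethylsilyl)hept-5-en-1-yn-3-yl]oxy}silane
Conditions: TBSCl, imidazole, DMF, rt
Reagents that add atoms: tert-butyldimethylsilyl chloride, CC(C)(C)[Si](C)(C)Cl
Why: standard silylation of a secondary alcohol; the C–O bond of the stereocentre is not touched and the heavier silyl ether is easier to handle than the free enynol.

Step 7
Reactants: 12 (R)-tert-butyldimethyl{[6-methyl-1-(trimethylsilyl)hept-5-en-1-yn-3-yl]oxy}silane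
Product: 13 (R)-tert-butyldimethyl[(6-methylhept-5-en-1-yn-3-yl)oxy]silane
Conditions: K2CO3 (0.2 equiv), MeOH, rt
Reagents that add atoms: none
Why: methoxide-mediated protodesilylation cleaves the alkynyl C–Si bond selectively, while the O-silyl ether should be stable to these conditions.

Step 8
Reactants: 13 (R)-tert-butyldimethyl[(6-methylhept-5-en-1-yn-3-yl)oxy]silane
Product: 14 (3R)-3-(tert-butyldimethylsilyloxy)-6-methyl-2-(tributylstannyl)hepta-1,5-diene
Conditions: Bu3SnH (2 equiv), Mo(CO)3(CNt-Bu)3 (3 mol %), hydroquinone (cat.), THF, 55 °C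
Reagents that add atoms: tributyltin hydride, CCCC[SnH](CCCC)CCCC
Why: molybdenum-catalysed hydrostannation of a propargylic alcohol derivative places tin on the internal, oxygen-proximal alkyne carbon by syn addition, the radical inhibitor suppressing the terminal (E)-stannane, and the trisubstituted alkene and the stereocentre should not be involved.

Step 9
Reactants: 14 (3R)-3-(tert-butyldimethylsilyloxy)-6-methyl-2-(tributylstannyl)hepta-1,5-diene
Product: 15 (3R)-3-(tert-butyldimethylsilyloxy)-2-iodo-6-methylhepta-1,5-diene
Conditions: I2 (1.05 equiv), CH2Cl2, 0 °C; aq. Na2S2O3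
Reagents that add atoms: iodine, II
Why: iododestannylation is an ipso electrophilic substitution at the vinyl carbon that is much faster than reversible iodine addition to the trisubstituted alkene.

Step 10
Reactants: 15 (3R)-3-(tert-butyldimethylsilyloxy)-2-iodo-6-methylhepta-1,5-diene; 5 3,6-bis(methoxymethoxy)benzene-1,2-dicarbaldehyde
Product: 18 3-[(3R)-3-(tert-butyldimethylsilyloxy)-6-methylhepta-1,5-dien-2-yl]-4,7-bis(methoxymethoxy)-1,3-dihydro-2-benzofuran-1-ol (epimer mixture), via 2-lithioalkene 16 (not isolated), via lithium alkoxy aldehyde 17 (not isolated)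
Conditions: 15, t-BuLi (2.1 equiv), Et2O, −78 °C; cannulated into 5 (1.2 equiv), THF, −78 °C; aq. NH4Cl
Reagents that add atoms: none
Why: iodine–lithium exchange at −78 °C gives the vinyllithium before any oxygen-to-carbon silyl shift can occur, 1,2-addition to one aldehyde of the symmetrical dialdehyde follows, and the resulting alkoxide closes onto the neighbouring aldehyde as a lactolate, which should protect against a second addition (the new carbinol and lactol centres are uncontrolled and are erased later).

Step 11
Reactants: 18 3-[(3R)-3-(tert-butyldimethylsilyloxy)-6-methylhepta-1,5-dien-2-yl]-4,7-bis(methoxymethoxy)-1,3-dihydro-2-benzofuran-1-ol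
Product: 20 1-(1-hydroxyprop-2-enyl)-2-[(3R)-3-(tert-butyldimethylsilyloxy)-1-hydroxy-6-methyl-2-methylenehept-5-enyl]-3,6-bis(methoxymethoxy)benzene (epimer mixture), via bromomagnesium alkoxy aldehyde 19 (not isolated)
Conditions: CH2=CHMgBr (4 equiv), THF, 0 °C → rt; aq. NH4Cl
Reagents that add atoms: vinylmagnesium bromide, C=C[Mg]Br
Why: Grignard addition to a lactol, in which the first equivalent deprotonates the hemiacetal so that it opens to the alkoxy aldehyde and a further equivalent adds to the freed aldehyde, should give the bis(allylic) diol as a mixture of carbinol epimers.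

Step 12
Reactants: 20 1-(1-hydroxyprop-2-enyl)-2-[(3R)-3-(tert-butyldimethylsilyloxy)-1-hydroxy-6-methyl-2-methylenehept-5-enyl]-3,6-bis(methoxymethoxy)benzene
Product: 21 (R)-2-[1-(tert-butyldimethylsilyloxy)-4-methylpent-3-enyl]-5,8-bis(methoxymethoxy)-1,4-dihydronaphthalene-1,4-diol (epimer mixture)
Conditions: second-generation Grubbs catalyst RuCl2(PCy3)(H2IMes)(=CHPh) (5–10 mol %), 1,4-benzoquinone (10 mol %), degassed CH2Cl2 (0.005 M), 40 °C; filtration through Et3N-deactivated silica
Reagents that add atoms: none
Why: Ring-closing olefin metathesis by the Chauvin mechanism: the benzylidene exchanges with the unhindered monosubstituted vinyl group on the C4 carbinol, the new ruthenium alkylidene adds intramolecularly to the 1,1-disubstituted alkene on the C1 carbinol, and cycloreversion of the ruthenacyclobutane forms C2=C3 and expels ethene. The closest known reaction type is the metathesis of ortho-bis(1-hydroxyallyl)benzenes to 1,4-dihydronaphthalene-1,4-diols that are subsequently oxidised to naphthoquinones. Ring A is closed as a six-membered ring by metathesis of two alkene termini held ortho to each other on ring B. No stereocentre is created: the two carbinol centres enter as epimer mixtures and are erased in step 13, and the silyloxy stereocentre takes no part. The step needs chemoselectivity among three alkenes, which the substrate secures because only the vinyl group can load the catalyst readily, only the 1,1-disubstituted alkene gives a six-membered ring, and the trisubstituted prenyl alkene is hindered and placed for a four- or nine-membered ring only. Acid-free conditions and the benzoquinone additive are meant to prevent dehydration of the diol to a naphthol and ruthenium-hydride isomerisation of the allylic alcohols to ketones.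

Step 13
Reactants: 21 (R)-2-[1-(tert-butyldimethylsilyloxy)-4-methylpent-3-enyl]-5,8-bis(methoxymethoxy)-1,4-dihydronaphthalene-1,4-diol
Product: 22 (R)-2-[1-(tert-butyldimethylsilyloxy)-4-methylpent-3-enyl]-5,8-bis(methoxymethoxy)naphthalene-1,4-dione
Conditions: activated MnO2 (20 equiv), CH2Cl2, rt
Reagents that add atoms: none
Why: MnO2 oxidation of alcohols that are both benzylic and allylic should convert both carbinols to carbonyls under neutral conditions and so give the quinone, with silyl ether, acetals and prenyl alkene untouched.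

Step 14
Reactants: 22 (R)-2-[1-(tert-butyldimethylsilyloxy)-4-methylpent-3-enyl]-5,8-bis(methoxymethoxy)naphthalene-1,4-dione
Product: 23 (R)-5,8-dihydroxy-2-(1-hydroxy-4-methylpent-3-enyl)naphthalene-1,4-dione
Conditions: 3 M aq. HCl/THF (1:3), 0 °C → rt, argon, dark
Reagents that add atoms: none
Why: acid hydrolysis of the two aryl methoxymethyl acetals (helped by the peri carbonyls, which chelate the freed phenols) and of the silyl ether should occur together, and the carbinol next to the electron-poor quinone resists ionisation so its configuration should be kept.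

Step 15
Reactants: 23 (R)-5,8-dihydroxy-2-(1-hydroxy-4-methylpent-3-enyl)naphthalene-1,4-dione; 24 3,4-dimethylpent-3-enoic acid
Product: 25 (R)-1-(5,8-dihydroxy-1,4-dioxo-1,4-dihydronaphthalen-2-yl)-4-methylpent-3-enyl 3,4-dimethylpent-3-enoate (CNP0163639.1)
Conditions: 24 (1.2 equiv), DCC (1.2 equiv), DMAP (0.1 equiv), CH2Cl2, 0 °C → rt
Reagents that add atoms: none
Why: Steglich esterification acylates the secondary alcohol selectively because the two phenols are locked in hydrogen bonds to the quinone carbonyls, and the C–O bond at the stereocentre is not broken, so the R configuration is retained.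

**Compound list**
1 | 2,5-dihydroxybenzaldehyde | O=Cc1cc(O)ccc1O | starting material
2 | 2,5-bis(methoxymethoxy)benzaldehyde | COCOc1ccc(OCOC)c(C=O)c1 | intermediate
3 | lithium amino alkoxide from 2 and lithium N,N,N′-trimethylethylenediamide | [Li]OC(N(C)CCN(C)C)c1cc(OCOC)ccc1OCOC | intermediate (not isolated)
4 | ortho-lithiated amino alkoxide | [Li]OC(N(C)CCN(C)C)c1c([Li])c(OCOC)ccc1OCOC | intermediate (not isolated)
5 | 3,6-bis(methoxymethoxy)benzene-1,2-dicarbaldehyde | O=Cc1c(OCOC)ccc(OCOC)c1C=O | intermediate
6 | 4-methylpent-3-enoic acid | CC(C)=CCC(=O)O | starting material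
7 | N-methoxy-N,4-dimethylpent-3-enamide | CC(C)=CCC(=O)N(C)OC | intermediate
8 | ethynyltrimethylsilane | C#C[Si](C)(C)C | starting material
9 | lithium (trimethylsilyl)acetylide | [Li]C#C[Si](C)(C)C | intermediate (not isolated)
10 | 6-methyl-1-(trimethylsilyl)hept-5-en-1-yn-3-one | CC(C)=CCC(=O)C#C[Si](C)(C)C | intermediate
11 | (R)-6-methyl-1-(trimethylsilyl)hept-5-en-1-yn-3-ol | CC(C)=CC[C@@H](O)C#C[Si](C)(C)C | intermediate
12 | (R)-tert-butyldimethyl{[6-methyl-1-(trimethylsilyl)hept-5-en-1-yn-3-yl]oxy}silane | CC(C)=CC[C@@H](O[Si](C)(C)C(C)(C)C)C#C[Si](C)(C)C | intermediate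
13 | (R)-tert-butyldimethyl[(6-methylhept-5-en-1-yn-3-yl)oxy]silane | CC(C)=CC[C@@H](O[Si](C)(C)C(C)(C)C)C#C | intermediate
14 | (3R)-3-(tert-butyldimethylsilyloxy)-6-methyl-2-(tributylstannyl)hepta-1,5-diene | CC(C)=CC[C@@H](O[Si](C)(C)C(C)(C)C)C(=C)[Sn](CCCC)(CCCC)CCCC | intermediate
15 | (3R)-3-(tert-butyldimethylsilyloxy)-2-iodo-6-methylhepta-1,5-diene | CC(C)=CC[C@@H](O[Si](C)(C)C(C)(C)C)C(I)=C | intermediate
16 | [(3R)-3-(tert-butyldimethylsilyloxy)-6-methylhepta-1,5-dien-2-yl]lithium | CC(C)=CC[C@@H](O[Si](C)(C)C(C)(C)C)C([Li])=C | intermediate (not isolated)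
17 | lithium alkoxide of 2-[(3R)-3-(tert-butyldimethylsilyloxy)-1-hydroxy-6-methyl-2-methylenehept-5-enyl]-3,6-bis(methoxymethoxy)benzaldehyde | CC(C)=CC[C@@H](O[Si](C)(C)C(C)(C)C)C(=C)C(O[Li])c1c(OCOC)ccc(OCOC)c1C=O | intermediate (not isolated)
18 | 3-[(3R)-3-(tert-butyldimethylsilyloxy)-6-methylhepta-1,5-dien-2-yl]-4,7-bis(methoxymethoxy)-1,3-dihydro-2-benzofuran-1-ol (epimer mixture) | CC(C)=CC[C@@H](O[Si](C)(C)C(C)(C)C)C(=C)C1OC(O)c2c(OCOC)ccc(OCOC)c12 | intermediate
19 | bromomagnesium alkoxide of 2-[(3R)-3-(tert-butyldimethylsilyloxy)-1-hydroxy-6-methyl-2-methylenehept-5-enyl]-3,6-bis(methoxymethoxy)benzaldehyde | CC(C)=CC[C@@H](O[Si](C)(C)C(C)(C)C)C(=C)C(O[Mg]Br)c1c(OCOC)ccc(OCOC)c1C=O | intermediate (not isolated)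
20 | 1-(1-hydroxyprop-2-enyl)-2-[(3R)-3-(tert-butyldimethylsilyloxy)-1-hydroxy-6-methyl-2-methylenehept-5-enyl]-3,6-bis(methoxymethoxy)benzene (epimer mixture) | COCOc1ccc(OCOC)c(C(O)C=C)c1C(O)C(=C)[C@@H](CC=C(C)C)O[Si](C)(C)C(C)(C)C | intermediate
21 | (R)-2-[1-(tert-butyldimethylsilyloxy)-4-methylpent-3-enyl]-5,8-bis(methoxymethoxy)-1,4-dihydronaphthalene-1,4-diol (epimer mixture) | CC(C)=CC[C@@H](O[Si](C)(C)C(C)(C)C)C1=CC(O)c2c(OCOC)ccc(OCOC)c2C1O | intermediate
22 | (R)-2-[1-(tert-butyldimethylsilyloxy)-4-methylpent-3-enyl]-5,8-bis(methoxymethoxy)naphthalene-1,4-dione | CC(C)=CC[C@@H](O[Si](C)(C)C(C)(C)C)C1=CC(=O)c2c(OCOC)ccc(OCOC)c2C1=O | intermediate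
23 | (R)-5,8-dihydroxy-2-(1-hydroxy-4-methylpent-3-enyl)naphthalene-1,4-dione | CC(C)=CC[C@@H](O)C1=CC(=O)c2c(O)ccc(O)c2C1=O | intermediate
24 | 3,4-dimethylpent-3-enoic acid | CC(C)=C(C)CC(=O)O | starting material
25 | (R)-1-(5,8-dihydroxy-1,4-dioxo-1,4-dihydronaphthalen-2-yl)-4-methylpent-3-enyl 3,4-dimethylpent-3-enoate | CC(C)=CC[C@@H](OC(=O)CC(C)=C(C)C)C1=CC(=O)c2c(O)ccc(O)c2C1=O | target

**Step count and risks**

Total step count: 15. Longest linear sequence: 13 steps (steps 3–15, from 6 to 25); the aromatic branch (steps 1 and 2) joins at step 10.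

Steps most likely to fail:

1. Step 12. The closure may stall at the hindered 1,1-disubstituted alkene, leaving time for ruthenium-hydride isomerisation of the free vinyl carbinol to an ethyl ketone, or the diol product may lose water and aromatise before it is oxidised. Fallback, setting out from 20: both carbinols are capped with TESOTf and 2,6-lutidine (CH2Cl2, −78 °C) to give the bis-O-triethylsilyl diene F1, which has no free allylic hydroxyl to isomerise or ionise. Metathesis with the catalyst of step 12 in toluene at 80 °C should then give the bis-O-triethylsilyl dihydronaphthalene F2. HF·pyridine buffered with pyridine (THF, 0 °C) removes the two triethylsilyl groups in the presence of the tert-butyldimethylsilyl ether, and the route is rejoined at 21.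

2. Step 14. Cleavage of the aryl acetals may be slow, and prolonged exposure of the freed naphthazarin carbinol to acid may cause loss of configuration or cyclisation of the hydroxyl onto the prenyl alkene. Fallback, setting out from 22: the silyl ether alone is cleaved with HF·pyridine/pyridine (THF, 0 °C) to give the bis(methoxymethyl) carbinol F3. This is esterified with 24 (DCC, DMAP, CH2Cl2, 0 °C) to give the bis(methoxymethyl) ester F4. The two peri acetals are then removed by chelation-assisted cleavage with BCl3 (CH2Cl2, −78 °C, short contact), so that the carbinol is never free under acid, and the route is rejoined at 25.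

3. Step 8. Regiocontrol of the hydrometalation may erode, with tin delivered to the terminal alkyne carbon because of the bulky silyloxy group. Fallback, setting out from 13: stannylcupration–protonation with Me3SnCu·SMe2 (from Me3SnLi and CuBr·SMe2) in THF at −78 °C in the presence of MeOH, a stoichiometric method known to convert 1-alkynes into 2-stannyl-1-alkenes, should give the 2-trimethylstannyl diene F5. Iododestannylation with I2 (CH2Cl2, 0 °C) rejoins the route at 15.

**Further compounds**
F1 | step 12 | 1-[1-(triethylsilyloxy)prop-2-enyl]-2-[(3R)-3-(tert-butyldimethylsilyloxy)-6-methyl-2-methylene-1-(triethylsilyloxy)hept-5-enyl]-3,6-bis(methoxymethoxy)benzene (epimer mixture) | CC(C)=CC[C@@H](O[Si](C)(C)C(C)(C)C)C(=C)C(O[Si](CC)(CC)CC)c1c(OCOC)ccc(OCOC)c1C(O[Si](CC)(CC)CC)C=C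
F2 | step 12 | (R)-2-[1-(tert-butyldimethylsilyloxy)-4-methylpent-3-enyl]-5,8-bis(methoxymethoxy)-1,4-bis(triethylsilyloxy)-1,4-dihydronaphthalene (epimer mixture) | CC(C)=CC[C@@H](O[Si](C)(C)C(C)(C)C)C1=CC(O[Si](CC)(CC)CC)c2c(OCOC)ccc(OCOC)c2C1O[Si](CC)(CC)CC
F3 | step 14 | (R)-2-(1-hydroxy-4-methylpent-3-enyl)-5,8-bis(methoxymethoxy)naphthalene-1,4-dione | CC(C)=CC[C@@H](O)C1=CC(=O)c2c(OCOC)ccc(OCOC)c2C1=O
F4 | step 14 | (R)-1-[5,8-bis(methoxymethoxy)-1,4-dioxo-1,4-dihydronaphthalen-2-yl]-4-methylpent-3-enyl 3,4-dimethylpent-3-enoate | CC(C)=CC[C@@H](OC(=O)CC(C)=C(C)C)C1=CC(=O)c2c(OCOC)ccc(OCOC)c2C1=O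
F5 | step 8 | (3R)-3-(tert-butyldimethylsilyloxy)-6-methyl-2-(trimethylstannyl)hepta-1,5-diene | CC(C)=CC[C@@H](O[Si](C)(C)C(C)(C)C)C(=C)[Sn](C)(C)C
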